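**Plan**

1. The target is 7-hydroxy-3,5,6,8-tetramethoxy-2-(4-methoxyphenyl)-4H-chromen-4-one. Retrosynthetically, O7–H is masked as a benzyl ether and the C3–OMe group is traced back to C3–H through O-methylation and C3 hydroxylation.
2. Ring C is then cut at three bonds at once, O1–C2, C4–C3 and C4a–C4. The C4 carbonyl lies between C4a of the fully substituted ring A and the C3–C2 unit, so it can be supplied as carbon monoxide joining an ortho-iodophenol (ring A) to 4-ethynylanisole (C2, C3 and ring B).
3. The iodophenol is traced back through its C–I, C–OMe and C–OH bonds to a symmetrical dibromide made from syringol benzyl ether.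
4. Forward order: ring A is dressed first (steps 1 to 5). Ring C is closed in the carbonylative annulation that also attaches ring B (step 6). C3 is then oxygenated and methylated and the benzyl group removed (steps 7 to 9).
5. Stereochemistry: the target has no stereocentre and no configured double bond, so nothing has to be set.

Key step: step 6

Assumption: carbon monoxide and the other small reagents are treated as reagents, not as numbered compounds, and the borate intermediates are written as the lithium trimethoxyborate complexes present before oxidation.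

**Route**

Step 1
Reactants: 1 2,6-dimethoxyphenol (syringol); 2 benzyl bromide
Product: 3 2-(benzyloxy)-1,3-dimethoxybenzene
Conditions: K2CO3, DMF, 60 °C
Reagents that add atoms: none
Why: Williamson ether synthesis, in which the phenoxide of 1 displaces bromide from the reactive benzylic halide by SN2.

Step 2
Reactants: 3 2-(benzyloxy)-1,3-dimethoxybenzene
Product: 4 3-(benzyloxy)-1,5-dibromo-2,4-dimethoxybenzene
Conditions: NBS (2.2 equiv), MeCN, 0 °C to rt
Reagents that add atoms: N-bromosuccinimide, O=C1CCC(=O)N1Br
Why: Electrophilic aromatic bromination should enter the two ring carbons that are ortho to one methoxy group and para to the other, because the central benzyloxy group is twisted out of conjugation and activates its para position only weakly.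

Step 3
Reactants: 4 3-(benzyloxy)-1,5-dibromo-2,4-dimethoxybenzene
Product: 7 3-(benzyloxy)-5-bromo-2,4-dimethoxyphenol, via aryllithium 5 (not isolated), via borate complex 6 (not isolated)
Conditions: n-BuLi (1.05 equiv), THF, −78 °C; B(OMe)3, −78 °C to 0 °C; AcOH, 30% aq. H2O2, 0 °C to rt
Reagents that add atoms: hydrogen peroxide, OO (the phenol oxygen); for intermediates 5 and 6 only: n-butyllithium, [Li]CCCC, and trimethyl borate, COB(OC)OC
Why: Bromine–lithium exchange on one of the two equivalent C–Br bonds, borate trapping and oxidative 1,2-aryl shift from boron to oxygen (boronate oxidation) should turn a single bromide into the phenol, the exchange being much faster than benzylic deprotonation at −78 °C.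

Step 4
Reactants: 7 3-(benzyloxy)-5-bromo-2,4-dimethoxyphenol
Product: 8 3-(benzyloxy)-2,4,5-trimethoxyphenol
Conditions: NaOMe (excess, in MeOH), CuI (20 mol %), DMF, 110 °C, argon; then aq. HCl
Reagents that add atoms: sodium methoxide, [Na+].[O-]C
Why: Ullmann-type copper-catalysed methoxylation of an aryl bromide, a reaction known to tolerate free bromophenols (as their phenoxides) and benzyl ethers.

Step 5
Reactants: 8 3-(benzyloxy)-2,4,5-trimethoxyphenol
Product: 9 3-(benzyloxy)-6-iodo-2,4,5-trimethoxyphenol
Conditions: NIS (1.05 equiv), MeCN, 0 °C, dark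
Reagents that add atoms: N-iodosuccinimide, O=C1CCC(=O)N1I
Why: Electrophilic aromatic iodination can only occur at the single unsubstituted ring carbon, which is ortho to the hydroxyl group and strongly activated, so the regiochemistry is unambiguous.

Step 6
Reactants: 9 3-(benzyloxy)-6-iodo-2,4,5-trimethoxyphenol; 10 4-ethynylanisole
Product: 12 7-(benzyloxy)-5,6,8-trimethoxy-2-(4-methoxyphenyl)-4H-chromen-4-one, via ynone 11 (not isolated)
Conditions: PdCl2(dppf) (5 mol %), CO (20 atm), Et2NH, 120 °C, autoclave
Reagents that add atoms: carbon monoxide, [C-]#[O+]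
Why: Zerovalent palladium formed in situ inserts into the C–I bond of 9, carbon monoxide inserts to give the aroylpalladium iodide, and amine-assisted alkynylation with 10 followed by reductive elimination forges C4a–C4 and C4–C3 as the ortho-hydroxyaryl ynone 11. The phenol oxygen, deprotonated by Et2NH, then adds to the alkyne carbon bearing the anisyl group in a 6-endo-dig oxa-Michael closure that forms O1–C2 and ring C. The closest known reaction type is the palladium-catalysed carbonylative Sonogashira annulation of ortho-iodophenols with terminal arylacetylenes to flavones. No stereocentre is created. Two selectivities are needed: carbonyl insertion before alkynylation, which the CO pressure and the doubly ortho-substituted arylpalladium (slow direct coupling, ready insertion) should secure, and 6-endo over 5-exo closure, which the secondary amine medium is known to favour over aurone formation. The iodide is the only carbon–halogen bond present, and the benzyl and methyl ethers are inert to the catalyst.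

Step 7
Reactants: 12 7-(benzyloxy)-5,6,8-trimethoxy-2-(4-methoxyphenyl)-4H-chromen-4-one
Product: 15 7-(benzyloxy)-3-hydroxy-5,6,8-trimethoxy-2-(4-methoxyphenyl)-4H-chromen-4-one, via 3-lithioflavone 13 (not isolated), via borate complex 14 (not isolated)
Conditions: LiN(i-Pr)2 (commercial solution, 1.2 equiv), THF, −78 °C; B(OMe)3, −78 °C to 0 °C; AcOH, 30% aq. H2O2, 0 °C to rt
Reagents that add atoms: hydrogen peroxide, OO (the C3 oxygen); for intermediates 13 and 14 only: lithium diisopropylamide, [Li+].CC(C)[N-]C(C)C, and trimethyl borate, COB(OC)OC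
Why: Carbonyl-directed lithiation of the flavone at C3, its most acidic C–H, followed by borate trapping at −78 °C and boronate oxidation is the established lithiation–borylation–oxidation route from flavones to flavonols.

Step 8
Reactants: 15 7-(benzyloxy)-3-hydroxy-5,6,8-trimethoxy-2-(4-methoxyphenyl)-4H-chromen-4-one
Product: 16 7-(benzyloxy)-3,5,6,8-tetramethoxy-2-(4-methoxyphenyl)-4H-chromen-4-one
Conditions: MeI, K2CO3, acetone, reflux
Reagents that add atoms: iodomethane, CI
Why: Williamson O-methylation of the acidic 3-hydroxyl group, the only free hydroxyl in the molecule.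

Step 9
Reactants: 16 7-(benzyloxy)-3,5,6,8-tetramethoxy-2-(4-methoxyphenyl)-4H-chromen-4-one
Product: 17 7-hydroxy-3,5,6,8-tetramethoxy-2-(4-methoxyphenyl)-4H-chromen-4-one
Conditions: H2 (1 atm), 10% Pd/C, EtOAc–MeOH, rt
Reagents that add atoms: none
Why: Catalytic hydrogenolysis cleaves the benzylic C–O bond selectively, and the tetrasubstituted C2–C3 double bond, the carbonyl and the five methyl ethers (the acid-sensitive 5-OMe included) should be untouched under these neutral conditions.

**Compound list**

1 | 2,6-dimethoxyphenol (syringol) | COc1cccc(OC)c1O | starting material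
2 | benzyl bromide | BrCc1ccccc1 | starting material
3 | 2-(benzyloxy)-1,3-dimethoxybenzene | COc1cccc(OC)c1OCc1ccccc1 | intermediate
4 | 3-(benzyloxy)-1,5-dibromo-2,4-dimethoxybenzene | COc1c(Br)cc(Br)c(OC)c1OCc1ccccc1 | intermediate
5 | [3-(benzyloxy)-5-bromo-2,4-dimethoxyphenyl]lithium | [Li]c1cc(Br)c(OC)c(OCc2ccccc2)c1OC | intermediate
6 | lithium [3-(benzyloxy)-5-bromo-2,4-dimethoxyphenyl]trimethoxyborate | [Li+].CO[B-](OC)(OC)c1cc(Br)c(OC)c(OCc2ccccc2)c1OC | intermediate
7 | 3-(benzyloxy)-5-bromo-2,4-dimethoxyphenol | Oc1cc(Br)c(OC)c(OCc2ccccc2)c1OC | intermediate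
8 | 3-(benzyloxy)-2,4,5-trimethoxyphenol | COc1cc(O)c(OC)c(OCc2ccccc2)c1OC | intermediate
9 | 3-(benzyloxy)-6-iodo-2,4,5-trimethoxyphenol | Oc1c(I)c(OC)c(OC)c(OCc2ccccc2)c1OC | intermediate
10 | 4-ethynylanisole (1-ethynyl-4-methoxybenzene) | C#Cc1ccc(OC)cc1 | starting material
11 | 1-[4-(benzyloxy)-2-hydroxy-3,5,6-trimethoxyphenyl]-3-(4-methoxyphenyl)prop-2-yn-1-one | COc1ccc(C#CC(=O)c2c(O)c(OC)c(OCc3ccccc3)c(OC)c2OC)cc1 | intermediate
12 | 7-(benzyloxy)-5,6,8-trimethoxy-2-(4-methoxyphenyl)-4H-chromen-4-one | COc1ccc(-c2cc(=O)c3c(OC)c(OC)c(OCc4ccccc4)c(OC)c3o2)cc1 | intermediate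
13 | [7-(benzyloxy)-5,6,8-trimethoxy-2-(4-methoxyphenyl)-4-oxo-4H-chromen-3-yl]lithium | COc1ccc(-c2oc3c(OC)c(OCc4ccccc4)c(OC)c(OC)c3c(=O)c2[Li])cc1 | intermediate
14 | lithium [7-(benzyloxy)-5,6,8-trimethoxy-2-(4-methoxyphenyl)-4-oxo-4H-chromen-3-yl]trimethoxyborate | [Li+].COc1ccc(-c2oc3c(OC)c(OCc4ccccc4)c(OC)c(OC)c3c(=O)c2[B-](OC)(OC)OC)cc1 | intermediate
15 | 7-(benzyloxy)-3-hydroxy-5,6,8-trimethoxy-2-(4-methoxyphenyl)-4H-chromen-4-one | COc1ccc(-c2oc3c(OC)c(OCc4ccccc4)c(OC)c(OC)c3c(=O)c2O)cc1 | intermediate
16 | 7-(benzyloxy)-3,5,6,8-tetramethoxy-2-(4-methoxyphenyl)-4H-chromen-4-one | COc1ccc(-c2oc3c(OC)c(OCc4ccccc4)c(OC)c(OC)c3c(=O)c2OC)cc1 | intermediate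
17 | 7-hydroxy-3,5,6,8-tetramethoxy-2-(4-methoxyphenyl)-4H-chromen-4-one | COc1ccc(-c2oc3c(OC)c(O)c(OC)c(OC)c3c(=O)c2OC)cc1 | target

**Count**

Total steps: 9. Longest linear sequence: 9 steps (1 to 17); compounds 2 and 10 enter as purchased reagents.

**Steps most likely to fail**

Step 6. The arylpalladium species may couple with the alkyne before carbon monoxide has inserted. The aroylpalladium may instead be captured by diethylamine (aminocarbonylation), or the ynone may close in the 5-exo mode. Oxidative addition into the hindered, electron-rich C–I bond may also be slow. The fallback sets out from 9 and comes back to the route at 12, forming the same three bonds without palladium or carbon monoxide. Commercial 3-(4-methoxyphenyl)propiolic acid is converted (EDC·HCl, MeNHOMe·HCl, i-Pr2NEt, CH2Cl2) into N-methoxy-N-methyl-3-(4-methoxyphenyl)prop-2-ynamide F1. Iodophenol 9 is treated with n-BuLi (2.1 equiv, THF, −78 °C), first deprotonating the phenol and then exchanging iodine, to give lithium 3-(benzyloxy)-6-lithio-2,4,5-trimethoxyphenolate F2. Acylation of F2 by F1 and aqueous work-up should give ynone 11, now isolated. Et2NH in EtOH at 60 °C then closes 11 to 12 by the same 6-endo oxa-Michael addition.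

Step 7. The 3-lithio species may ring-open by β-elimination of the phenoxide if the temperature rises. Benzylic deprotonation of the benzyl ether followed by Wittig rearrangement may compete, and deprotonation may be incomplete. The fallback sets out from 12 and comes back at 15 by an electrophilic rather than an anionic oxygenation. Dimethyldioxirane (acetone–CH2Cl2, 0 °C to rt) should epoxidise the C2–C3 enol ether double bond to the racemic cis-fused 7-(benzyloxy)-2,3-epoxy-5,6,8-trimethoxy-2-(4-methoxyphenyl)chroman-4-one F3. Catalytic p-TsOH in CHCl3 then opens the epoxide and tautomerises it to flavonol 15.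

Step 4. The bromide may be lost reductively (protodebromination), the electron-rich phenoxide may be oxidised at high temperature, or the coupling may stall on the deactivated ring. The fallback sets out from 7 and comes back at 8, replacing the C–O coupling by hydroxylation and O-methylation on a protected phenol.
- MOMCl and i-Pr2NEt in CH2Cl2 give 3-(benzyloxy)-1-bromo-2,4-dimethoxy-5-(methoxymethoxy)benzene F4.
- n-BuLi (THF, −78 °C) gives [3-(benzyloxy)-2,4-dimethoxy-5-(methoxymethoxy)phenyl]lithium F5.
- B(OMe)3 gives lithium [3-(benzyloxy)-2,4-dimethoxy-5-(methoxymethoxy)phenyl]trimethoxyborate F6.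
- H2O2 with aq. NaOH gives 3-(benzyloxy)-2,4-dimethoxy-5-(methoxymethoxy)phenol F7.
- MeI and K2CO3 in acetone give 3-(benzyloxy)-1,2,4-trimethoxy-5-(methoxymethoxy)benzene F8.
- Dilute HCl in MeOH at 40 °C removes the methoxymethyl group, leaving the benzyl ether intact, to give 8.

**Further compounds**

F1 | step 6 | N-methoxy-N-methyl-3-(4-methoxyphenyl)prop-2-ynamide | CON(C)C(=O)C#Cc1ccc(OC)cc1
F2 | step 6 | lithium 3-(benzyloxy)-6-lithio-2,4,5-trimethoxyphenolate | [Li+].[O-]c1c([Li])c(OC)c(OC)c(OCc2ccccc2)c1OC
F3 | step 7 | 7-(benzyloxy)-2,3-epoxy-5,6,8-trimethoxy-2-(4-methoxyphenyl)chroman-4-one (racemic, cis-fused; one enantiomer drawn) | COc1ccc(cc1)[C@]12O[C@H]1C(=O)c1c(OC)c(OC)c(OCc3ccccc3)c(OC)c1O2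
F4 | step 4 | 3-(benzyloxy)-1-bromo-2,4-dimethoxy-5-(methoxymethoxy)benzene | COCOc1cc(Br)c(OC)c(OCc2ccccc2)c1OC
F5 | step 4 | [3-(benzyloxy)-2,4-dimethoxy-5-(methoxymethoxy)phenyl]lithium | [Li]c1cc(OCOC)c(OC)c(OCc2ccccc2)c1OC
F6 | step 4 | lithium [3-(benzyloxy)-2,4-dimethoxy-5-(methoxymethoxy)phenyl]trimethoxyborate | [Li+].CO[B-](OC)(OC)c1cc(OCOC)c(OC)c(OCc2ccccc2)c1OC
F7 | step 4 | 3-(benzyloxy)-2,4-dimethoxy-5-(methoxymethoxy)phenol | COCOc1cc(O)c(OC)c(OCc2ccccc2)c1OC
F8 | step 4 | 3-(benzyloxy)-1,2,4-trimethoxy-5-(methoxymethoxy)benzene | COCOc1cc(OC)c(OC)c(OCc2ccccc2)c1OC
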